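**Strategy.** The target is cut at the benzylic C8–C9 methylene–methylene bond of the nonanoyl chain, next to the 4-hydroxyphenyl ring. In the retron this bond is a styrenyl C8=C9 double bond, made in one operation by ruthenium-catalysed olefin cross-metathesis of two terminal alkenes. One is 1-(2-hydroxy-6-methoxyphenyl)non-8-en-1-one, which already carries the complete, unprotected 2-hydroxy-6-methoxyphenyl ketone ring and C1–C8. The other is 4-acetoxystyrene, which brings C9 and the phenol ring. The step exploits the fact that C9 is benzylic to the 4-oxygenated ring (a styrene) and that the chain has no stereocentre, so the alkene geometry is erased by hydrogenation; acetate methanolysis in the same pot ends the route.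

Key step: step 2

Remark: the target has no stereocentre. C1–C9 denote the nonan-1-one chain (C1 = carbonyl carbon, C9 = benzylic carbon on the 4-hydroxyphenyl ring). Compounds 1, 2 and 5 are taken as commercial.

**Step 1**
Reactants: 1 1-(2-hydroxy-6-methoxyphenyl)ethan-1-one; 2 7-bromohept-1-ene
Product: 4 1-(2-hydroxy-6-methoxyphenyl)non-8-en-1-one, via dilithium phenoxide-enolate 3 (not isolated)
Conditions: LDA (2.2 equiv), THF, −78 → 0 °C; then 2 (1.2 equiv), DMPU, −78 °C → rt; 1 M HCl work-up
Reagents that add atoms: none
Why: Two equivalents of LDA should convert 1 into the phenoxide–enolate dianion, whose enolate carbon is far more nucleophilic than the lithium phenoxide oxygen, so SN2 reaction with the primary bromide 2 should give C-alkylation at the methyl carbon (dianion alkylation of an o-hydroxyacetophenone) and leave the terminal alkene untouched.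

**Step 2**
Reactants: 4 1-(2-hydroxy-6-methoxyphenyl)non-8-en-1-one; 5 4-ethenylphenyl acetate (4-acetoxystyrene)
Product: 6 4-[(1E)-9-(2-hydroxy-6-methoxyphenyl)-9-oxonon-1-en-1-yl]phenyl acetate
Conditions: Grubbs II (5 mol%), 5 (3 equiv), CH2Cl2, 40 °C, argon sweep
Reagents that add atoms: none
Why: Olefin cross-metathesis by the Chauvin mechanism: the Ru alkylidene passes through ruthenacyclobutanes by [2+2] cycloaddition and cycloreversion with the terminal alkene of 4 and the vinyl group of 5, joining C8 to C9 and releasing ethene, whose removal drives the reaction. The closest known reaction type is the Grubbs II cross-metathesis of a terminal aliphatic alkene with a styrene. No ring is closed and no stereocentre is formed; the E alkene should predominate, but its geometry is irrelevant because step 3 saturates it. The selectivity needed is cross- over homo-coupling, secured by using the inexpensive styrene 5 in excess and by the homodimer of 4 re-entering the cycle through secondary metathesis. Chemoselectivity rests on the tolerance of the catalyst for the hydrogen-bonded phenol, the hindered aryl ketone and the aryl acetate, so 4 needs no protecting group.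

**Step 3**
Reactants: 6 4-[(1E)-9-(2-hydroxy-6-methoxyphenyl)-9-oxonon-1-en-1-yl]phenyl acetate
Product: 8 1-(2-hydroxy-6-methoxyphenyl)-9-(4-hydroxyphenyl)nonan-1-one, via saturated aryl acetate 7 (not isolated)
Conditions: H2 (1 atm), 10% Pd/C, EtOAc–MeOH, rt; N2 purge; then K2CO3 (0.2 equiv), MeOH, rt; filter, aq. NH4Cl wash
Reagents that add atoms: none
Why: Heterogeneous catalytic hydrogenation should saturate the disubstituted styrenyl C8=C9 bond much faster than it touches the doubly ortho-substituted, hydrogen-bonded aryl ketone, and base-catalysed transesterification (Zemplén-type methanolysis) should then free the phenol from the aryl acetate without affecting the methyl ether.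

**Compound list**
1 | 1-(2-hydroxy-6-methoxyphenyl)ethan-1-one (2'-hydroxy-6'-methoxyacetophenone) | COc1cccc(O)c1C(C)=O | starting material
2 | 7-bromohept-1-ene | C=CCCCCCBr | starting material
3 | dilithium phenoxide-enolate of 1 (not isolated) | [Li+].[Li+].COc1cccc([O-])c1C(=C)[O-] | intermediate
4 | 1-(2-hydroxy-6-methoxyphenyl)non-8-en-1-one | COc1cccc(O)c1C(=O)CCCCCCC=C | intermediate
5 | 4-ethenylphenyl acetate (4-acetoxystyrene) | C=Cc1ccc(OC(C)=O)cc1 | starting material
6 | 4-[(1E)-9-(2-hydroxy-6-methoxyphenyl)-9-oxonon-1-en-1-yl]phenyl acetate | COc1cccc(O)c1C(=O)CCCCCC/C=C/c1ccc(OC(C)=O)cc1 | intermediate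
7 | 4-[9-(2-hydroxy-6-methoxyphenyl)-9-oxononyl]phenyl acetate (not isolated) | COc1cccc(O)c1C(=O)CCCCCCCCc1ccc(OC(C)=O)cc1 | intermediate
8 | 1-(2-hydroxy-6-methoxyphenyl)-9-(4-hydroxyphenyl)nonan-1-one (CNP0117926.0) | COc1cccc(O)c1C(=O)CCCCCCCCc1ccc(O)cc1 | target

**Total step count:** 3
**Longest linear sequence:** 3

**Steps most likely to fail, with fallbacks**

Step 1. The SN2 reaction of the dianion at the unactivated primary bromide may be slow. Proton exchange between alkylated product and unreacted dianion could then compete, giving over-alkylation at C2 and incomplete conversion. The fallback replaces enolate alkylation by acylation of an aryl nucleophile. It does not branch from a numbered compound: it sets out from commercial non-8-enoic acid and 1,3-dimethoxybenzene in place of 1 and 2, and comes back to the route at compound 4. Non-8-enoic acid would be converted with CDI and N,O-dimethylhydroxylamine hydrochloride (CH2Cl2, rt) into N-methoxy-N-methylnon-8-enamide F1. 1,3-Dimethoxybenzene would be lithiated between its two methoxy groups (n-BuLi, THF, 0 °C → rt; directed ortho-metalation) to 2-lithio-1,3-dimethoxybenzene F2. F2 should be acylated by F1 (−78 → 0 °C, 1 M HCl quench) to 1-(2,6-dimethoxyphenyl)non-8-en-1-one F3. BCl3 (1.1 equiv, CH2Cl2, −78 → 0 °C) should then cleave only one methyl ether, through the boron chelate to the ketone oxygen, and give 4.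

Step 2. Homodimerisation of both alkenes may compete, and chelation of ruthenium by the o-hydroxy ketone could slow the catalyst, leaving the cross-coupling incomplete. The fallback forms the same C8=C9 bond by Wittig olefination. It sets out from compound 4 and comes back to the route at compound 8. Lemieux–Johnson cleavage of the terminal alkene of 4 (OsO4 cat., NaIO4, 2,6-lutidine, dioxane–H2O) should give 8-(2-hydroxy-6-methoxyphenyl)-8-oxooctanal F4. 4-(Benzyloxy)benzyl chloride and PPh3 (toluene, reflux) would give [4-(benzyloxy)benzyl]triphenylphosphonium chloride F5. The ylide from F5 (NaHMDS, THF, 0 °C, in excess to allow for the phenol) should attack the aldehyde in preference to the hindered aryl ketone and give 9-[4-(benzyloxy)phenyl]-1-(2-hydroxy-6-methoxyphenyl)non-8-en-1-one F6 as an E/Z mixture. Hydrogenation (H2, Pd/C, EtOAc–MeOH) should then saturate the alkene and cleave the benzyl ether in one operation to give 8.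

Step 3. Over-reduction may occur: the aryl ketone could be hydrogenated or hydrogenolysed at its benzylic carbon during prolonged contact with Pd/C. The fallback replaces catalytic hydrogenation by metal-free diimide transfer, which reduces only the non-polar C=C bond. It sets out from compound 6 and comes back to the route at compound 7. Treatment of 6 with 2-nitrobenzenesulfonylhydrazide and Et3N (CH2Cl2, rt) should give 7, which is then methanolysed as in step 3. This fallback makes no new compound (F0).

**Further compounds**
F1 | step 1 | N-methoxy-N-methylnon-8-enamide | C=CCCCCCCC(=O)N(C)OC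
F2 | step 1 | 2-lithio-1,3-dimethoxybenzene | [Li]c1c(OC)cccc1OC
F3 | step 1 | 1-(2,6-dimethoxyphenyl)non-8-en-1-one | COc1cccc(OC)c1C(=O)CCCCCCC=C
F4 | step 2 | 8-(2-hydroxy-6-methoxyphenyl)-8-oxooctanal | COc1cccc(O)c1C(=O)CCCCCCC=O
F5 | step 2 | [4-(benzyloxy)benzyl]triphenylphosphonium chloride | [Cl-].c1ccc(COc2ccc(C[P+](c3ccccc3)(c3ccccc3)c3ccccc3)cc2)cc1
F6 | step 2 | 9-[4-(benzyloxy)phenyl]-1-(2-hydroxy-6-methoxyphenyl)non-8-en-1-one (E/Z mixture) | COc1cccc(O)c1C(=O)CCCCCCC=Cc1ccc(OCc2ccccc2)cc1
F0 | step 3 | none | none
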